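The ratio I looked at first was the enzyme in the south flask to the enzyme in the north-west run: twice on the charge, but 3.44 once the impurity is taken off. The two look nearly the same and differ in loading.

| setting | south | north-west | flask |
|---|---|---|---|
| starting material | 0.10 M | 0.10 M | 0.10 M |
| enzyme | 0.02 mol% | 0.01 mol% | 0.02 mol% |
| impurity | 5.9 µM | 5.9 µM | 5.9 µM |
| remark | the very flask that is asked about, followed so far | run made earlier |  |
| time |  |  | 15 min |

south run (percent of the starting material charged)

| time / min | target / % |
|---|---|
| 2.00 | 13 |
| 4.00 | 19 |
| 6.00 | 17 |
| 8.00 | 17 |
| 10.0 | 23 |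
| 12.0 | 22 |
| 15.0 | 20 |

north-west run (percent of the starting material charged)

| time / s | target / % |
|---|---|
| 10.0 | 2 |
| 12.0 | 3 |
| 20.0 | 2 |
| 30.0 | 5 |
| 50.0 | 1 |
| 80.0 | 8 |

(each reading ± 2 percentage points)

- alpha: at 15 min add starting material, 50.0% of the amount charged, then wait 5.0 min
- gamma: change nothing and wait 5.0 min more
- zeta: at 15 min add enzyme, 50.0% of the amount charged, then wait 5.0 min

- the volume of additions can be left aside
- a reading or a percentage of target counts all its forms, free or not

- target, in percent of the starting material first charged, at 15 min
- what to do for the largest gain in target; "none" if nothing gains more than 2 percentage points (alpha / gamma / zeta / none)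
- target present, in percent of the starting material first charged, after gamma
- target present, in percent of the starting material first charged, after zeta

I assumed that each impurity removes one enzyme, which these readings do not prove. So I counted the usable enzyme U, charged enzyme less impurity:

U(south) = 20.0 µM − 5.9 µM = 14.1 µM

U(north-west) = 10.0 µM − 5.9 µM = 4.10 µM

South's readings from 4.00 min on average 19.7%, with about 80.3% of the starting material left, so I read that stall as lost enzyme. Then:

N = 19.7% × 0.10 M / 14.1 µM = 1390

N is the target made per usable enzyme, a turnover number. With it I expected north-west to stop near 5.72%; its last reading, 8%, carries a scatter of 2 percentage points. In the south flask, the 10.0 µM of enzyme in zeta meets no impurity on my assumption, so it should add 14 points, reaching 33.6%. Alpha and gamma add no enzyme, so I chose zeta.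

The forecast gave 20.5% now, 20.5% after gamma and 32% after zeta, and chose zeta, saying “I take enzyme death as more likely”. My zeta figure stands higher.

The south flask gave 24.0% now, 24.8% after gamma and 33.3% after zeta. Zeta gained 9.4 points, alpha 0.61 points and gamma 0.88 points.

    starting material + enzyme → target + enzyme, rate k1*[starting material]*[enzyme]/(1 + ([starting material]/Km1) + ([starting material]/Ksi1)^2) (0.0880 M, 31.0 mM, k = 10000 M⁻¹ s⁻¹)
    enzyme + target ⇌ idle complex, settled at all times (K = 910 M⁻¹)
    enzyme + impurity → spent catalyst A (k = 52000 M⁻¹ s⁻¹)
    enzyme → spent catalyst B (k = 0.0480 s⁻¹)

The south flask had not quite come to rest at 15 min: free enzyme stood at 0.207% and idle complex at 4.52% of the catalyst charge, together 0.945 µM. Multiplied by N, that enzyme is worth 1.3 points. Left ten times as long, the flask reaches 25.9%, a rise of 1.9 points, with free enzyme and idle complex both at 0% and 74.1% of the starting material still present.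

For the neighbouring flask with 0.05 mol% of enzyme, U is 44.1 µM, and N gives a stop near 61.3%. The computed result for that flask at 15 min is 67.1%.

(Readings and results were computed with made-up constants, noise included.)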